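## Structural features

Echinoclathrine B is an achiral anilide made of a benzene ring (ring A), a 2-methylpyridine ring (ring B) and a saturated thirteen-carbon acyl chain. Ring A is 1,2,3-trisubstituted: C1 carries the free phenolic hydroxyl, C2 the amide nitrogen and C3 a single bond to C4 of ring B, so the nitrogen sits in the most crowded position, between an oxygen and a twisted heteroaryl group. The chain is bound through its carbonyl carbon to that nitrogen and ends, twelve methylene groups further on, in an S-acetyl thioester. There is no stereocentre and no fused or bridged ring, so the problem is regiochemistry on ring A and functional-group compatibility. The fragile groups are: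
- the thioacetate, which is lost to amines, hydroxide, alkoxides, hydrides and strong Lewis acids;
- the ortho-aminophenol that precedes the amide, which oxidises in air;
- the ortho-hydroxy anilide, which can close to a benzoxazole in hot acid;
- the basic pyridine nitrogen, which binds Lewis acids and can be quaternised by alkyl halides.

The real difficulty is the contiguous O, N, C-aryl array. Electrophilic substitution of a phenol or an anilide does not put nitrogen between the other two groups, and a cross-coupling needs a ready-made 1,2,3-trisubstituted arene. The key step uses the fact that the oxygen at C1 borders the C2–C3 edge of ring A: an aryne across C2 and C3 with an alkoxy group at C1 is polarised so that a carbon nucleophile enters at C3 and the metal is left at C2 to accept electrophilic nitrogen.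

## Logic of the disconnections

**15 to 11 and 13 (through 14).** The amide N–C(O) bond is cut. It is the one bond whose rupture separates the aromatic half from the chain in a single move, and it lets the sulfur be installed on the chain alone, away from the oxidisable aminophenol. The target falls into a two-ring amine and a linear acid. The forward step must acylate nitrogen in preference to the neighbouring phenol oxygen and must activate 13 as 14 without touching the thioester, which excludes nucleophilic amines and strong base.

**13 to 12.** The C13–S bond is cut. A primary bromide displaced by a sulfur nucleophile that already carries its acetyl group avoids any free thiol and any separate S-acetylation. The gain is a bought ω-bromo acid. The forward step needs sulfur to outrun the carboxylate as nucleophile, which the soft, more nucleophilic sulfur anion should ensure.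

**11 to 10.** The phenol O–H is traced back to an O–CH3 bond. The methyl ether is kept because it is the group that directs the lithiation, polarises the aryne and survives both organolithium and Grignard reagents, and because the fluoroarene 3 that carries it is a cheap bulk chemical. An acetal-type ether would save the Lewis acid step but would have to be bought as a speciality reagent or made with a carcinogenic chloromethyl ether, so it is held in reserve. The forward cleavage must be done before the chain is attached, since the thioester would not tolerate the Lewis acid, and must use excess reagent because two basic nitrogens bind it.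

**10 to 8.** The two N–H bonds are traced back to the N=N=N unit. Nitrogen can only be delivered to a carbanion as an electrophile, and an azide is the smallest such form that reduces cleanly to the amine. The forward reduction must be mild enough not to trigger nitrene chemistry of the ortho-biaryl azide and must leave the pyridine ring alone.

**8 to 3 and 2 (through 4, 5, 6 and 7).** Two bonds are cut together: ring A C3 to pyridine C4, and ring A C2 to nitrogen. Both sit on adjacent carbons next to the C1 oxygen, which is the signature of a 3-alkoxyaryne 5 that is opened by a carbon nucleophile and then quenched at the neighbouring carbon. The crowded 1,2,3-pattern collapses into two monofunctional arenes. The forward step needs: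
- regioselective addition to 5;
- no free alkyl-metal in the flask, since it would compete for the aryne or deprotonate the pyridine methyl group;
- a low stationary concentration of 4, so that it does not arylate itself;
- an azide-transfer reagent slim enough to reach the flanked carbon–magnesium bond of 6.

**2 to 1.** The C–Mg bond is traced back to a C–Br bond by halogen–magnesium exchange. This gives the 4-pyridyl nucleophile from a stable, bought bromide without strongly basic conditions that would metalate the methyl group. The exchange reagent must be used in slight deficit so that none of it enters the key flask.

## Other disconnections considered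

**Alternative 1:** The cut is the ring A C1–O bond, with the phenol oxygen traced back to the carbonyl oxygen of the amide.

- Forward: Suzuki–Miyaura coupling of 1 with a commercial ortho-aminophenylboronic ester would give 2-(2-methylpyridin-4-yl)aniline A1. Acylation with the acid chloride of 12 would give the ω-bromo anilide A2. Constant-current oxidation of A2 at a graphite anode in hexafluoroisopropanol would join the amide oxygen to the one free ortho carbon and close the oxazole of 2-(12-bromododecyl)-4-(2-methylpyridin-4-yl)-1,3-benzoxazole A3. Acid-mediated hydration of the C=N bond would reopen the ring to the ortho-hydroxy anilide, and thioacetate displacement would finish.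
- In favour: the oxygen is installed by C–H functionalisation with current as the only oxidant. No organolithium, no azide, no boron tribromide and no protecting group are needed, and the amide exists before the phenol, so N against O acylation never arises. On these safety and selectivity points it is better than the chosen plan.
- Against: the cyclisation relies on oxidising the anilide to an amidyl radical or arene radical cation. Ring A here carries a pyridyl group that will be hydrogen-bonded or protonated in the fluorinated alcohol, which raises the oxidation potential. The position para to nitrogen is open and could take up solvent or couple. An aliphatic amide stabilises the cyclised cation less than a benzamide would. The ring-opening must stop at the amide, and A2, A3 and the opened bromide each hold a pyridine and a primary bromide and may self-quaternise.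
- Comparison: on structure, it makes the biaryl bond by standard cross-coupling and adds oxygen last, whereas the chosen plan makes C–C and C–N together on a ring that already has its oxygen. On mechanism, its regiochemistry rests on five-membered ring closure winning over para attack in a radical-cation manifold, whereas the chosen plan rests on ground-state polarisation of an aryne, which is the more predictable control element. On step economy it needs about five steps against six, which is better, with an equal longest linear sequence of five.

**Alternative 2:** The cut runs through ring A itself, at C1–C2 and C3–C4, so the benzene ring is built and not decorated.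

- Forward: the pyranyl N-alkynyl carbamate A4, in which the carbamate oxygen of a 2-pyranon-3-yl unit and a pyridyl-substituted ynamide share one nitrogen, would be heated. The ynamide adds across C3 and C6 of the pyranone in an intramolecular Diels–Alder reaction, the bridged lactone expels CO2, and the N-(4-methoxybenzyl) benzoxazolone A5 results. Removal of the benzyl group and hydroxide opening of the cyclic carbamate would give 11, where the chosen route would be rejoined.
- In favour: the tether fixes the positions of oxygen, nitrogen and pyridyl by connectivity alone, so on regiocontrol it is at least the equal of the chosen plan and needs no electronic bias. It uses no organolithium and no azide, which is better on hazard. Oxygen and nitrogen stay masked together as a carbamate that shields the aminophenol from air until late, which is better on handling.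
- Against: A4 has to be assembled from a hydroxypyranone carbamate and a pyridyl bromoalkyne by N-alkynylation under CuSO4·5H2O and 1,10-phenanthroline, and an enol-type carbamate is an activated acyl donor that may not survive the base. The three-atom tether with two sp carbons makes a strained transition state. Two extra unmasking steps follow, one of them a forcing hydrolysis.
- Comparison: on structure it is the most ambitious, making two ring bonds and two rings in one step against two bonds and no ring in the chosen plan. On mechanism it is a thermal pericyclic cascade driven by irreversible loss of CO2, clean in principle but dependent on a precursor of uncertain stability. On step economy it needs about nine or ten steps against six, which is clearly worse.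

**Alternative 3:** Two bonds are cut: ring A C2–N and the bond from the amide carbonyl to the first methylene of the chain.

- Forward: 2-methoxy-6-(2-methylpyridin-4-yl)benzoic acid A6 would be converted into the aroyl azide A7. Thermolysis would give the isocyanate A8 by Curtius rearrangement. Dodec-11-enylmagnesium bromide A9, added to the same flask, would give the anilide A10. Ether cleavage and radical anti-Markovnikov addition of the S-acetyl donor to the terminal alkene would complete 15.
- In favour: nitrogen arrives by ipso migration with complete positional fidelity, equal to the chosen plan on regiocontrol. The amide is made by a carbon nucleophile, so N against O selectivity does not arise, which is better. Two bonds form in one flask, equal to the chosen key step in bond economy.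
- Against: A6 is a 2,6-disubstituted benzoic acid that needs a hindered cross-coupling and a hindered ester hydrolysis. An azide is still handled, so there is no gain in hazard. A9 must be prepared separately. The end game has an ordering conflict: the thioester would not survive ether cleavage by a boron Lewis acid, while doing the ether cleavage first exposes the alkene to HBr and leaves a phenol that may retard the radical chain.
- Comparison: on structure it attaches the chain early and carries a long lipophilic tail through the late steps, whereas the chosen plan joins two finished halves at the end. On mechanism both depend on one reactive intermediate, isocyanate against aryne, captured by a Grignard reagent. On step economy it needs about eight steps against six, which is worse.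

Key step: step 2

Remark on the chemistry: no structure needed correction; the chain is read as tridecanoyl (carbonyl carbon plus twelve methylenes) with the S-acetyl group on C13, 2 is formed and used as its LiCl complex in THF, and 8 is handled only in solution.

## Route

Step 1
Reactants: 1 4-bromo-2-methylpyridine
Product: 2 (2-methylpyridin-4-yl)magnesium chloride (LiCl complex, THF solution, titrated and used directly)
Conditions: iPrMgCl·LiCl (0.98 equiv), THF, 0 °C → rt, 2 h
Reagents that add atoms: isopropylmagnesium chloride–lithium chloride complex, CC(C)[Mg]Cl.[Li+].[Cl-]
Why: Bromine–magnesium exchange with the turbo-Grignard reagent: the sp2 carbanion on the electron-poor pyridine ring is more stable than isopropyl, so the equilibrium lies on the side of 2 and 2-bromopropane. The slight deficit of exchange reagent keeps isopropyl–magnesium out of the aryne flask, and a Grignard reagent should not metalate the ring methyl group at this temperature.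

Step 2
Reactants: 3 1-fluoro-3-methoxybenzene; 2 (2-methylpyridin-4-yl)magnesium chloride
Product: 8 4-(2-azido-3-methoxyphenyl)-2-methylpyridine, via (2-fluoro-6-methoxyphenyl)lithium 4 (not isolated), via 3-methoxybenzyne 5 (not isolated), via [2-methoxy-6-(2-methylpyridin-4-yl)phenyl]magnesium chloride 6 (not isolated), via tosyltriazenide magnesium salt 7 (not isolated)
Conditions: 3 (1.05 equiv), s-BuLi (1.0 equiv), THF, −78 °C, 1 h; add slowly to 2 (1.5 equiv) in THF, −20 °C → rt, 3 h; TsN3 (1.6 equiv, solution in toluene), −40 → 0 °C; aq. Na4P2O7, rt; extractive work-up below 30 °C in the dark, product kept as a solution and never taken to dryness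
Reagents that add atoms: tosyl azide (4-methylbenzenesulfonyl azide), Cc1ccc(cc1)S(=O)(=O)N=[N+]=[N-]
Why: sec-Butyllithium removes the one proton of 3 that lies between fluorine and oxygen (directed ortho-metalation, both groups acidify and coordinate), giving 4 with no alkyllithium left over because 3 is in slight excess. When the cold solution of 4 meets the warmer solution of 2 it loses LiF to give aryne 5, and slow addition into an excess of 2 keeps 4 too dilute to arylate itself. The methoxy group withdraws electron density through the sigma frame and distorts the strained triple bond, so the carbon remote from oxygen is the more electrophilic terminus; the carbanion of 2 bonds there, forming the ring A C3 to pyridine C4 bond, and the carbon–magnesium bond of 6 lies at C2, where induction and O-to-Mg chelation stabilise it. Carbon and not pyridine nitrogen should attack, because the C–Mg bond is by far the stronger nucleophile and the ring nitrogen is engaged by magnesium and lithium cations. Although 6 is flanked on both sides, it only has to reach the slim terminal nitrogen of tosyl azide; the triazenide 7 so formed fragments into 8 and sulfinate during the pyrophosphate work-up, which forms the C2–N bond. The closest known reaction type is the one-flask union of a lithiated fluoroarene, an aryl Grignard reagent and an electrophile to give 2-substituted 3-alkoxybiaryls, combined with azide transfer from sulfonyl azides to arylmagnesium halides. No ring is closed and no stereocentre is formed, so there is no mode of closure or stereocontrol to assign. The one selectivity the step needs is the regiochemistry of addition to 5, and the methoxy group at C1 provides it: the incoming carbon ends up meta to oxygen (C3) and the magnesium, later the azide, ortho to it (C2).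

Step 3
Reactants: 8 4-(2-azido-3-methoxyphenyl)-2-methylpyridine
Product: 10 2-methoxy-6-(2-methylpyridin-4-yl)aniline, via N-aryl triphenyliminophosphorane 9 (not isolated)
Conditions: PPh3 (1.3 equiv on total azide), THF, rt, 2 h; then H2O, 60 °C, 6 h; acid–base extraction (1 M HCl, then NaOH to pH 10)
Reagents that add atoms: none
Why: Staudinger reduction: the phosphine adds to the terminal nitrogen, the phosphazide loses N2 at room temperature to give 9, and water hydrolyses the P=N bond to the aniline and Ph3P=O. The basic product is separated from the phosphine oxide by extraction into acid, and the low temperature of N2 loss avoids nitrene insertion into ring B.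

Step 4
Reactants: 10 2-methoxy-6-(2-methylpyridin-4-yl)aniline
Product: 11 2-amino-3-(2-methylpyridin-4-yl)phenol
Conditions: BBr3 (4 equiv), CH2Cl2, −78 °C → rt, 12 h; ice-water, NaHCO3 to pH 7–8, argon; used at once
Reagents that add atoms: none
Why: Lewis acid cleavage of an aryl methyl ether: boron binds the ether oxygen, bromide attacks the methyl group in an SN2 step, and the aryloxyborane is hydrolysed on work-up. Four equivalents are used because the pyridine nitrogen and the amino group each hold one equivalent, and no thioester or amide is present yet.

Step 5
Reactants: 12 13-bromotridecanoic acid
Product: 13 13-(acetylsulfanyl)tridecanoic acid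
Conditions: KSC(O)CH3 (2.2 equiv), DMF, rt, 12 h; then 1 M HCl
Reagents that add atoms: potassium thioacetate, CC(=O)[S-].[K+]
Why: SN2 displacement of a primary bromide by the soft thioacetate anion; the carboxylate formed by the first equivalent is a far poorer nucleophile, so ester oligomers should not form, and acidification returns the free acid.

Step 6
Reactants: 13 13-(acetylsulfanyl)tridecanoic acid; 11 2-amino-3-(2-methylpyridin-4-yl)phenol
Product: 15 echinoclathrine B, S-(13-{[2-hydroxy-6-(2-methylpyridin-4-yl)phenyl]amino}-13-oxotridecyl) ethanethioate, via 13-(acetylsulfanyl)tridecanoyl chloride 14 (not isolated)
Conditions: 13 (1.0 equiv), (COCl)2 (1.2 equiv), DMF (cat.), CH2Cl2, 0 °C → rt, evaporate; then 11 (1.1 equiv), EtOAc/sat. aq. NaHCO3, 0 °C → rt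
Reagents that add atoms: none
Why: Acid chloride formation through the Vilsmeier-type chloroiminium leaves the S-acetyl thioester untouched, as there is no free thiol. Schotten–Baumann acylation then favours the neutral amino group over the un-ionised phenol, which bicarbonate does not deprotonate, and any ester formed on the neighbouring oxygen can pass its acyl group to nitrogen. Cold bicarbonate is too weak a nucleophile and base to cleave the thioacetate.

## Compound list

1 | 4-bromo-2-methylpyridine | Cc1cc(Br)ccn1 | starting material
2 | (2-methylpyridin-4-yl)magnesium chloride (LiCl complex in THF) | Cc1cc([Mg]Cl)ccn1 | intermediate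
3 | 1-fluoro-3-methoxybenzene | COc1cccc(F)c1 | starting material
4 | (2-fluoro-6-methoxyphenyl)lithium | COc1cccc(F)c1[Li] | intermediate (not isolated)
5 | 3-methoxybenzyne (1-methoxy-2,3-didehydrobenzene) | COC1=CC=CC#C1 | intermediate (not isolated)
6 | [2-methoxy-6-(2-methylpyridin-4-yl)phenyl]magnesium chloride | COc1cccc(-c2ccnc(C)c2)c1[Mg]Cl | intermediate (not isolated)
7 | chloromagnesium 1-[2-methoxy-6-(2-methylpyridin-4-yl)phenyl]-3-tosyltriazenide | COc1cccc(-c2ccnc(C)c2)c1N=NN([Mg]Cl)S(=O)(=O)c1ccc(C)cc1 | intermediate (not isolated)
8 | 4-(2-azido-3-methoxyphenyl)-2-methylpyridine | COc1cccc(-c2ccnc(C)c2)c1N=[N+]=[N-] | intermediate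
9 | N-[2-methoxy-6-(2-methylpyridin-4-yl)phenyl]triphenyliminophosphorane | COc1cccc(-c2ccnc(C)c2)c1N=P(c1ccccc1)(c1ccccc1)c1ccccc1 | intermediate (not isolated)
10 | 2-methoxy-6-(2-methylpyridin-4-yl)aniline | COc1cccc(-c2ccnc(C)c2)c1N | intermediate
11 | 2-amino-3-(2-methylpyridin-4-yl)phenol | Nc1c(O)cccc1-c1ccnc(C)c1 | intermediate
12 | 13-bromotridecanoic acid | OC(=O)CCCCCCCCCCCCBr | starting material
13 | 13-(acetylsulfanyl)tridecanoic acid | CC(=O)SCCCCCCCCCCCCC(=O)O | intermediate
14 | 13-(acetylsulfanyl)tridecanoyl chloride | CC(=O)SCCCCCCCCCCCCC(=O)Cl | intermediate (not isolated)
15 | echinoclathrine B, S-(13-{[2-hydroxy-6-(2-methylpyridin-4-yl)phenyl]amino}-13-oxotridecyl) ethanethioate | CC(=O)SCCCCCCCCCCCCC(=O)Nc1c(O)cccc1-c1ccnc(C)c1 | target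

## Step count and least certain steps

Total step count: 6 (steps 1 to 6). Longest linear sequence: 5 (steps 1, 2, 3, 4 and 6, running 1 → 2 → 8 → 10 → 11 → 15). Step 5 is a one-step side branch.

**Step 2 (key step).** Three processes could erode it:
- capture of the aryne by the aryllithium that generates it, or by pyridine nitrogen in place of the pyridyl carbanion, because a pyridyl Grignard reagent is a weaker carbon nucleophile than the aryl Grignard reagents usually used;
- proton transfer from the ring methyl group to the aryl–metal species, which would give azide-free biaryl after the quench;
- incomplete azide transfer to the doubly flanked carbon–magnesium bond.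

The surplus of 2 is azidated as well, which is why the crude solution is never concentrated to dryness; step 3 turns that by-product into a water-soluble aminopyridine. The fallback gives up the aryne and the azide and uses cross-coupling. Setting out from 1, Miyaura borylation (B2pin2, Pd(dppf)Cl2, KOAc, dioxane, 90 °C) would give 2-methyl-4-(4,4,5,5-tetramethyl-1,3,2-dioxaborolan-2-yl)pyridine F1. Suzuki–Miyaura coupling of F1 with bought 2-bromo-6-methoxyaniline F2 (Pd(dppf)Cl2, K2CO3, dioxane/H2O, 90 °C) would give the aniline directly and return to the route at 10.

**Step 6.** The hindered, weakly nucleophilic amine may react slowly, so that acylation on oxygen, double acylation or hydrolysis of the acid chloride in the two-phase medium compete. Partial loss of the S-acetyl group during work-up is also possible. The fallback puts the chain on before the phenol is freed and brings the sulfur in last. Setting out from 10 and 12, oxalyl chloride would convert 12 into 13-bromotridecanoyl chloride F3. F3 would acylate 10 (pyridine, CH2Cl2, 0 °C → rt) to 13-bromo-N-[2-methoxy-6-(2-methylpyridin-4-yl)phenyl]tridecanamide F4. BBr3 in CH2Cl2 would cleave the ether to 13-bromo-N-[2-hydroxy-6-(2-methylpyridin-4-yl)phenyl]tridecanamide F5. KSC(O)CH3 in DMF at room temperature would displace the bromide and return to the route at 15. F4 and F5 would be carried forward promptly and dilute, since they hold a pyridine and a primary bromide.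

**Step 4.** Sequestration of the Lewis acid by the two basic nitrogens may leave the cleavage incomplete, and the amphoteric, electron-rich aminophenol may oxidise during neutralisation and extraction. The fallback changes the oxygen protecting group so that no Lewis acid is needed. Setting out from 2, bought 1-fluoro-3-(methoxymethoxy)benzene F6 would take the place of 3 under the conditions of step 2. It would be lithiated to [2-fluoro-6-(methoxymethoxy)phenyl]lithium F7, which would give 3-(methoxymethoxy)benzyne F8. Addition of 2 would give [2-(methoxymethoxy)-6-(2-methylpyridin-4-yl)phenyl]magnesium chloride F9, and tosyl azide would give chloromagnesium 1-[2-(methoxymethoxy)-6-(2-methylpyridin-4-yl)phenyl]-3-tosyltriazenide F10. Work-up would give 4-[2-azido-3-(methoxymethoxy)phenyl]-2-methylpyridine F11. PPh3 in THF would convert F11 into N-[2-(methoxymethoxy)-6-(2-methylpyridin-4-yl)phenyl]triphenyliminophosphorane F12. Warm aqueous HCl would then hydrolyse both the P=N bond and the acetal in one flask and return to the route at 11, obtained as its air-stable hydrochloride.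

**Step 1.** The exchange may be slow or incomplete at a temperature low enough to avoid addition of organomagnesium species to the pyridine ring of unreacted 1. Any isopropyl–magnesium left would compete for the aryne in step 2. The fallback uses the much faster halogen–lithium exchange. Setting out from 1, n-BuLi (1.0 equiv, Et2O/THF, −78 °C) would give (2-methylpyridin-4-yl)lithium F13, and transmetalation with MgCl2 in THF at −78 °C → 0 °C would return to the route at 2.

**Step 3.** Hydrolysis of the hindered N-aryl iminophosphorane may stall, and heating before the phosphine has consumed the azide could cause loss of N2 with nitrene insertion into ring B. The fallback replaces phosphorus chemistry by catalytic hydrogenation. Setting out from 8, after filtration through silica to remove sulfur residues, H2 (1 atm) over palladium on carbon (Pd/C) in EtOAc/MeOH at room temperature would return to the route at 10 without any new compound.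

## Further compounds

F1 | step 2 | 2-methyl-4-(4,4,5,5-tetramethyl-1,3,2-dioxaborolan-2-yl)pyridine | Cc1cc(B2OC(C)(C)C(C)(C)O2)ccn1
F2 | step 2 | 2-bromo-6-methoxyaniline | COc1cccc(Br)c1N
F3 | step 6 | 13-bromotridecanoyl chloride | ClC(=O)CCCCCCCCCCCCBr
F4 | step 6 | 13-bromo-N-[2-methoxy-6-(2-methylpyridin-4-yl)phenyl]tridecanamide | COc1cccc(-c2ccnc(C)c2)c1NC(=O)CCCCCCCCCCCCBr
F5 | step 6 | 13-bromo-N-[2-hydroxy-6-(2-methylpyridin-4-yl)phenyl]tridecanamide | Oc1cccc(-c2ccnc(C)c2)c1NC(=O)CCCCCCCCCCCCBr
F6 | step 4 | 1-fluoro-3-(methoxymethoxy)benzene | COCOc1cccc(F)c1
F7 | step 4 | [2-fluoro-6-(methoxymethoxy)phenyl]lithium | COCOc1cccc(F)c1[Li]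
F8 | step 4 | 3-(methoxymethoxy)benzyne | COCOC1=CC=CC#C1
F9 | step 4 | [2-(methoxymethoxy)-6-(2-methylpyridin-4-yl)phenyl]magnesium chloride | COCOc1cccc(-c2ccnc(C)c2)c1[Mg]Cl
F10 | step 4 | chloromagnesium 1-[2-(methoxymethoxy)-6-(2-methylpyridin-4-yl)phenyl]-3-tosyltriazenide | COCOc1cccc(-c2ccnc(C)c2)c1N=NN([Mg]Cl)S(=O)(=O)c1ccc(C)cc1
F11 | step 4 | 4-[2-azido-3-(methoxymethoxy)phenyl]-2-methylpyridine | COCOc1cccc(-c2ccnc(C)c2)c1N=[N+]=[N-]
F12 | step 4 | N-[2-(methoxymethoxy)-6-(2-methylpyridin-4-yl)phenyl]triphenyliminophosphorane | COCOc1cccc(-c2ccnc(C)c2)c1N=P(c1ccccc1)(c1ccccc1)c1ccccc1
F13 | step 1 | (2-methylpyridin-4-yl)lithium | Cc1cc([Li])ccn1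
F0 | step 3 | none | none
A1 | alternative 1 | 2-(2-methylpyridin-4-yl)aniline | Cc1cc(-c2ccccc2N)ccn1
A2 | alternative 1 | 13-bromo-N-[2-(2-methylpyridin-4-yl)phenyl]tridecanamide | Cc1cc(-c2ccccc2NC(=O)CCCCCCCCCCCCBr)ccn1
A3 | alternative 1 | 2-(12-bromododecyl)-4-(2-methylpyridin-4-yl)-1,3-benzoxazole | Cc1cc(-c2cccc3oc(CCCCCCCCCCCCBr)nc23)ccn1
A4 | alternative 2 | 2-oxo-2H-pyran-3-yl N-(4-methoxybenzyl)-N-[(2-methylpyridin-4-yl)ethynyl]carbamate | COc1ccc(CN(C#Cc2ccnc(C)c2)C(=O)OC2=CC=COC2=O)cc1
A5 | alternative 2 | 3-(4-methoxybenzyl)-4-(2-methylpyridin-4-yl)-1,3-benzoxazol-2(3H)-one | Cc1cc(-c2cccc3oc(=O)n(Cc4ccc(OC)cc4)c23)ccn1
A6 | alternative 3 | 2-methoxy-6-(2-methylpyridin-4-yl)benzoic acid | COc1cccc(-c2ccnc(C)c2)c1C(=O)O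
A7 | alternative 3 | 2-methoxy-6-(2-methylpyridin-4-yl)benzoyl azide | COc1cccc(-c2ccnc(C)c2)c1C(=O)N=[N+]=[N-]
A8 | alternative 3 | 4-(2-isocyanato-3-methoxyphenyl)-2-methylpyridine | COc1cccc(-c2ccnc(C)c2)c1N=C=O
A9 | alternative 3 | dodec-11-en-1-ylmagnesium bromide | Br[Mg]CCCCCCCCCCC=C
A10 | alternative 3 | N-[2-methoxy-6-(2-methylpyridin-4-yl)phenyl]tridec-12-enamide | COc1cccc(-c2ccnc(C)c2)c1NC(=O)CCCCCCCCCCC=C
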